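Amounts come first: the charge gives 0.558 M of L against 0.93 M of E, and every X.L and every L.J binds one L.

in all of them: E 0.93 M; L 0.558 M; time 1.5 min

| flask | temperature |
|---|---|
| ochre | 20 °C |
| blue | 110 °C |
| red | 80 °C |
| green | 50 °C |

    J → D (k1 = 0.0802 s⁻¹, Ea1 = 100 kJ mol⁻¹)
    X + L → X.L (k2 = 0.283 M⁻¹ s⁻¹, Ea2 = 55.0 kJ mol⁻¹)
    L + J → L.J (k3 = 0.856 M⁻¹ s⁻¹, Ea3 = 59.0 kJ mol⁻¹)
    E ⇌ X, rate k4*(cs4 - [X]) while solid is left; crystals form when [X] > cs4 (cs4 = 0.93 M, k4 = 0.115 s⁻¹)
    X ⇌ J (K5 = 2.3, k5 = 0.0331 s⁻¹, Ea5 = 106 kJ mol⁻¹, ΔH5 = −9.00 kJ mol⁻¹)
    (constants at 80 °C)

- given per volume of solution although it is solid: E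
- the list of constants is for 80 °C, to be carried to other temperatures by the activation energies and enthalpies
- at the start none of E is in solution
- what has only dissolved of E counts as not reacted

* the flask that comes out highest in amount of L.J, in percent of the E charged, or "all alike" when all lie within 1.5 percentage points (ochre / blue / red / green / all alike)
* L.J at the end, in percent of the E charged, ochre
* L.J at the end, in percent of the E charged, blue
* L.J at the end, in percent of the E charged, red
* L.J at the end, in percent of the E charged, green

E has to dissolve before it reacts, but the gap to saturation halves in 6.03 s, much shorter than the run of 90 s, so I treat E as X from early on and ask what the amounts leave free. L charged over E charged is 60.0%. I call this the L ceiling: X.L and L.J together, as fractions of the E charged, cannot pass it. So at least 40.0% of the charge has to stand as X, J or D.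

The ceiling bounds the sum, but the question is how L.J fares within it. X to J has 51.0 kJ mol⁻¹ more activation energy than X + L, while L + J has 4.00 kJ mol⁻¹ more. From ochre to blue, X to J speeds up 27000 times and L + J 290 times, so heat makes J faster than it speeds J's capture. But J to D has 41.0 kJ mol⁻¹ more activation energy than L + J, a smaller gap than the first, so I put blue first, then red, green and ochre. By hand I get that order and the ceiling, and no yields.

The forecast gives 0.04% for ochre, 3% for green, 15% for red and 22% for blue, and names blue, saying “J competes best for L and blue comes out highest”.

The simulation names blue, with 0.0320% for ochre, 2.45% for green, 12.2% for red and 23.1% for blue.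

In blue at 0.0789 min, L goes to X.L 1.5 times as fast as to L.J at that moment, and blue ends with 34.0% X.L against 23.1% L.J, as fractions of the E charged, an amount ratio of 1.47. Together these make 57.1% under the L ceiling of 60.0%, with 4.9% of the L still unbound. The neighbour of blue charged with 1.6 M of E has its ceiling at 34.9%, and there 0.080% of the L stays unbound, while X.L and L.J add up to 34.9% of the E charged, 20.7% as X.L and 14.2% as L.J.

All constants are made up; the flask was simulated.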